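The runs were generated by integration on assumed constants; scatter was added.

Counted in percent of the Z charged, X is a small charge, and I carry one quantity through these flasks: the X ceiling, the share of the Z charged that X can draw away if each X holds one Z, 5.00%.

| setting | dawn | autumn | west | south | north |
|---|---|---|---|---|---|
| Z | 0.45 M | 0.45 M | 0.45 M | 0.45 M | 0.45 M |
| E | 0.27 M | 2.6 M | 0.225 M | 0.900 M | 1.80 M |
| X | 0.0225 M | 0.0225 M | 0.0225 M | 0.0225 M | 0.0225 M |
| remark | run made earlier | run made earlier |  |  |  |
| time |  |  | 6.0 d | 6.0 d | 6.0 d |

| run | time / d | D / % | Z / % |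
|---|---|---|---|
| dawn | 0.625 | 11.4 | 49.8 |
| dawn | 1.25 | 9.5 | 49.3 |
| dawn | 2.00 | 9.9 | 49.2 |
| dawn | 3.00 | 9.7 | 49.9 |
| dawn | 4.00 | 9.9 | 50.1 |
| autumn | 0.333 | 99.7 | 0 |
| autumn | 0.500 | 96.7 | 0 |
| autumn | 0.833 | 97.8 | 0 |
| autumn | 1.67 | 97.8 | 0 |
| autumn | 2.50 | 97.5 | 2.2 |
| autumn | 4.00 | 97.7 | 0 |

(scatter of a reading: 1 percentage point)



- final D, as a percentage of the Z charged, for each flask in turn (west, south, north)

Take the given numbers in turn. You need not know the time well, since the dawn run reads Z 49.8% at 0.625 d and 50.1% at 4.00 d, which agree within the scatter of 1 percentage point. The E charge you do need: in the dawn run the Z gone plus the D read come to 59.8% of E bound against 60.0% charged, so I read E as the limiting reagent there and the plateau as a stop with Z still in the flask. The south flask carries 2.00 E per Z and, if X reaches its ceiling and the remainder becomes D, needs 1.95, a spare of 0.0500, so that charge has to be right. For the south and north flasks I count the Z held by X as the shortfall from full D. The autumn run stands short of full D by 2.13% on average, less than the ceiling. My own reckoning therefore puts the south flask at 95.0%, with the ceiling reached, and the north flask between that and 97.9%; for the west flask I have no figure of my own.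

The forecast gives 6.8%, 75% and 96%, its south figure lower than mine, and says of that figure that “the 2% deficit is poorly determined and might not be M”.

The flasks give 7.25%, 94.7% and 96.4% of D.

    Z + E → G (k = 0.0224 M⁻¹ min⁻¹)
    E + G → D (k = 0.0152 M⁻¹ min⁻¹)
    G + X → L (k = 0.0521 M⁻¹ min⁻¹)

In the south flask at 6.00 d, L stands at 5.00%, level with the X ceiling, and D at 94.7% lies just under the 95.0% it leaves. In the north flask 29% of the X charge is still unbound at 6.00 d, so the ceiling times the part used gives a loss of 3.57% and D of 96.4%, and the flask holds L 3.57% beside D 96.4%.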